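**Retrosynthetic overview**

1. The strategy rests on ring A: C1 is quaternary (CH3 and an acyl carbon) and is bonded to allylic C2 (sec-butyl) beside C3=C4. This γ,δ-unsaturated carbonyl array is what a [3,3] shift of an ester enolate leaves when its alcohol oxygen sits on C4.
2. Target ⇒ O-silyl 5,6-diol + 3-methylglutaconic anhydride (C5 ester made last). The 3-hydroxypropanoyl chain ⇐ C1 carboxylic acid via the methyl ketone and a formaldehyde aldol.
3. Decalin acid ⇐ trans-fused 4-(E)-alkenyl-1-methyl δ-lactone on ring B (Ireland–Claisen ring contraction: C1–C2 formed, C4–O broken).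
4. Lactone ⇐ ring-B aldehyde (C4) + (E)-alkenylmagnesium reagent from (R)-2-methylbutanoic acid. Aldehyde ⇐ C4a ketone (methoxymethylene Wittig). Ring B carries C8 from (R)-pulegone, C8a from an enolate alkylation, C5/C6 from a hydroxyl-directed dihydroxylation.
5. Ring order: ring B (chiral pool) → δ-lactone ring (step 14) → ring A by contraction of that lactone (step 16).

Key step: step 16

Assumption: the decalin locants C1–C8a of the target are used for all intermediates, and lactone 23 is carried on as its mixture of C1 epimers (its SMILES shows the epimer with the equatorial methyl group).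

**Route**

Step 1
Reactants: 1 (R)-pulegone
Product: 2 pulegone oxide (spiro-epoxide of the isopropylidene group, both epoxide diastereomers)
Conditions: 30% H2O2, LiOH·H2O (cat.), MeOH, 0 °C → rt
Reagents that add atoms: hydrogen peroxide, OO
Why: Weitz–Scheffer nucleophilic epoxidation of the enone C=C should be clean, and the epoxide configuration is of no consequence because both epoxide carbons lose it in steps 2 and 3.

Step 2
Reactants: 2 pulegone oxide
Product: 3 (5R)-5-methyl-2-(phenylsulfanyl)cyclohexan-1-one (C2 epimers)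
Conditions: PhSNa, THF, reflux; H2O
Reagents that add atoms: sodium benzenethiolate, [Na+].[S-]c1ccccc1
Why: SN2 opening of the α,β-epoxy ketone by thiolate at the α-carbon gives a β-alkoxide that expels acetone by retro-aldol cleavage, leaving the α-sulfanyl ketone with the C8 methyl stereocentre untouched.

Step 3
Reactants: 3 (5R)-5-methyl-2-(phenylsulfanyl)cyclohexan-1-one
Product: 5 (R)-5-methylcyclohex-2-en-1-one, via α-sulfinyl ketone 4 (not isolated)
Conditions: mCPBA (1 equiv), CH2Cl2, −78 °C; then CaCO3, toluene, 110 °C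
Reagents that add atoms: none
Why: Sulfide oxidation followed by thermal syn-elimination of the sulfoxide (sulfoxide pyrolysis) can only engage the C6 hydrogens and should give the C5=C6 enone regiospecifically.

Step 4
Reactants: 5 (R)-5-methylcyclohex-2-en-1-one; 6 methyl bromoacetate
Product: 8 methyl 2-[(1S,6R)-6-methyl-2-oxocyclohex-3-en-1-yl]acetate, via lithium dienolate 7 (not isolated)
Conditions: LDA, THF, −78 °C; then 6, DMPU, −78 → −30 °C
Reagents that add atoms: none
Why: Kinetic α′-deprotonation gives the cross-conjugated dienolate, and enolate alkylation with the reactive bromoacetate should occur anti to the adjacent C8 methyl group, setting C8a trans, which is also the thermodynamically preferred diequatorial arrangement.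

Step 5
Reactants: 8 methyl 2-[(1S,6R)-6-methyl-2-oxocyclohex-3-en-1-yl]acetate
Product: 9 methyl 2-[(1S,2S,6R)-2-hydroxy-6-methylcyclohex-3-en-1-yl]acetate
Conditions: NaBH4, CeCl3·7H2O, MeOH, −78 °C
Reagents that add atoms: none
Why: Luche 1,2-reduction spares the ester and delivers hydride axially, giving the pseudo-equatorial allylic alcohol (trans to the C8a side chain), which is needed only to steer step 6 and is removed again in step 8.

Step 6
Reactants: 9 methyl 2-[(1S,2S,6R)-2-hydroxy-6-methylcyclohex-3-en-1-yl]acetate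
Product: 10 triol ester: methyl 2-(2,3,4-trihydroxy-6-methylcyclohexyl)acetate with the C5,C6-cis-diol anti to the C4a hydroxyl
Conditions: OsO4 (cat.), NMO, acetone–H2O, rt
Reagents that add atoms: N-methylmorpholine N-oxide, C[N+]1([O-])CCOCC1; water, O
Why: Upjohn syn-dihydroxylation should take place on the face anti to the allylic hydroxyl group, which puts both new oxygens (C5, C6) trans to the C8 methyl group and cis to the C8a side chain.

Step 7
Reactants: 10 triol ester
Product: 11 C5,C6-acetonide alcohol (free C4a–OH)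
Conditions: Me2C(OMe)2, PPTS (cat.), acetone, rt
Reagents that add atoms: 2,2-dimethoxypropane, COC(C)(C)OC
Why: Acetal formation is selective for the cis-C5,C6-diol (cis-fused dioxolane) over the trans-C4a,C5 pair.

Step 8
Reactants: 11 acetonide alcohol
Product: 12 acetonide ketone (C4a=O, C8a–CH2CO2Me trans to C8–CH3)
Conditions: Dess–Martin periodinane, NaHCO3, CH2Cl2, rt
Reagents that add atoms: none
Why: Dess–Martin oxidation under buffered, non-basic conditions should give the α-alkoxy ketone without epimerisation at C8a or β-elimination of the C6 oxygen.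

Step 9
Reactants: 12 acetonide ketone
Product: 13 methyl enol ether (C4a=CH–OMe, E/Z mixture)
Conditions: Ph3P(CH2OMe)Cl, KHMDS, THF, 0 °C; then 12, −78 °C → rt
Reagents that add atoms: (methoxymethyl)triphenylphosphonium chloride, [Cl-].COC[P+](c1ccccc1)(c1ccccc1)c1ccccc1
Why: Wittig olefination with the methoxymethylene ylide homologates the ketone by the C4 carbon; the ylide does not attack the methyl ester and should add faster than it enolises the ketone at low temperature.

Step 10
Reactants: 13 methyl enol ether
Product: 14 aldehyde (C4 formyl group equatorial on C4a, trans to both C5–O and the C8a side chain)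
Conditions: TsOH·H2O (cat.), acetone–H2O, 40 °C; then K2CO3, MeOH, 0 °C
Reagents that add atoms: water, O
Why: Enol ether hydrolysis in wet acetone spares the acetonide, and base equilibration at the epimerisable C4a should give the equatorial aldehyde, since an axial formyl group would be 1,3-diaxial to the C6 oxygen and the equatorial C5–O bond is poorly aligned for E1cB loss.

Step 11
Reactants: 15 (R)-2-methylbutanoic acid
Product: 16 (R)-2-methylbutan-1-ol
Conditions: LiAlH4, Et2O, 0 °C → reflux
Reagents that add atoms: none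
Why: Hydride reduction of the acid does not touch the α-stereocentre.

Step 12
Reactants: 16 (R)-2-methylbutan-1-ol
Product: 17 (R)-2-methylbutanal
Conditions: TEMPO (cat.), KBr (cat.), NaOCl, NaHCO3, CH2Cl2–H2O, 0 °C
Reagents that add atoms: none
Why: The buffered TEMPO/hypochlorite oxidation is fast and near-neutral, so the configurationally labile α-methyl aldehyde should form without racemisation; it is used at once as a solution.

Step 13
Reactants: 17 (R)-2-methylbutanal
Product: 18 (R,E)-1-iodo-3-methylpent-1-ene
Conditions: CrCl2, CHI3, THF, 0 °C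
Reagents that add atoms: iodoform, IC(I)I
Why: Takai olefination is non-basic, so the α-centre is safe, and it is (E)-selective.

Step 14
Reactants: 18 (R,E)-1-iodo-3-methylpent-1-ene; 14 aldehyde
Product: 21 trans-fused 4-[(R,E)-3-methylpent-1-enyl] δ-lactone (C1 = CH2; alkenyl group equatorial on C4, cis to C4a–H), via alkenylmagnesium bromide 19 (not isolated), via bromomagnesium alkoxide 20 (not isolated)
Conditions: 18, t-BuLi (2 equiv), Et2O, −78 °C; MgBr2·OEt2; then 14, −78 °C → rt
Reagents that add atoms: none
Why: Iodine–lithium exchange and transmetalation keep the (E)-geometry, and the alkenyl Grignard reagent should add to the aldehyde in the Felkin–Anh sense (C4a–C5 bond anti to the nucleophile), reinforced by 1,3-anti induction from the C5 oxygen of this anti α-alkyl β-alkoxy aldehyde, which sets C4 with the alkenyl group on the side of C4a–H; the magnesium alkoxide then lactonises onto the methyl ester on warming.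

Step 15
Reactants: 21 δ-lactone
Product: 23 1-methyl δ-lactone (C1 epimers), via lithium enolate 22 (not isolated)
Conditions: LDA, THF, −78 °C; then MeI, −78 → −40 °C
Reagents that add atoms: iodomethane, CI
Why: Lactone enolate alkylation installs the C1 methyl group, and its configuration is irrelevant because C1 becomes trigonal again in step 16.

Step 16
Reactants: 23 1-methyl δ-lactone
Product: 27 decalin carboxylic acid (ring A closed; C1: CH3 axial, CO2H equatorial; C2: sec-butyl cis to CO2H), via lithium enolate 24 (not isolated), via silyl ketene acetal 25 (not isolated), via silyl ester 26 (not isolated)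
Conditions: LDA, THF, −78 °C; TBSCl, DMPU, −78 → 0 °C; then toluene, 110 °C; K2CO3, MeOH–H2O, rt; then pH 4
Reagents that add atoms: none
Why: Deprotonation at C1 and O-silylation give the lactone silyl ketene acetal 25, whose C1=C(OSi)–O–C4–C3=C2 array undergoes a concerted suprafacial [3,3] shift (Ireland–Claisen rearrangement) in which C1–C2 forms while C4–O breaks; the closest known reaction is the ring contraction of alkenyl lactone silyl ketene acetals to cycloalkene carboxylic acids. Ring A (C1, C2, C3, C4, C4a, C8a) closes by this ring contraction through a bicyclo[2.2.2]octane-like boat array with C1 and C4 at the bridgeheads, so it is not an exo/endo nucleophilic closure and no Baldwin mode applies. C1 is controlled by the C4 stereocentre: the alkenyl group is delivered to the face of the ketene acetal on which it stands (that of C4a–H), which leaves the methyl group axial and the carboxyl carbon equatorial, and the ring fixes the ketene acetal geometry so that both C1 epimers of 23 converge. C2 is controlled by the boat array together with the (E)-alkene, which turn the sec-butyl group toward the O–C(OSi) bridge and hence cis to the carboxyl group. The step needs facial and boat-versus-chair selectivity: the lactone ring enforces the boat, and the trans fusion to the chair of ring B twists the C4a–C8a bond in the sense that the boat of the 4-equatorial alkenyl epimer requires, whereas the C4 epimer would have to twist against ring B. The silyl ester 26 is hydrolysed on work-up.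

Step 17
Reactants: 27 decalin carboxylic acid
Product: 28 C1 methyl ketone
Conditions: MeLi (4 equiv), Et2O, 0 °C → rt; inverse quench into cold aq. NH4Cl
Reagents that add atoms: methyllithium, [Li]C
Why: Addition of methyllithium to the lithium carboxylate stops at the gem-dialkoxide, which gives the methyl ketone on hydrolysis (ketone synthesis from a carboxylic acid), a reaction that works at neopentyl-type centres and leaves the acetonide and alkene intact.

Step 18
Reactants: 28 methyl ketone
Product: 30 β-hydroxy ketone (C1–CO–CH2CH2OH), via lithium enolate 29 (not isolated)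
Conditions: LDA (2.1 equiv), THF, −78 °C; then 1H-benzotriazole-1-methanol, −78 → −40 °C
Reagents that add atoms: 1H-benzotriazole-1-methanol (formaldehyde donor), OCn1nnc2ccccc12
Why: The ketone has a single enolisable position (CH3), and aldol addition of its lithium enolate to monomeric formaldehyde released in situ should give the 3-hydroxypropanoyl chain.

Step 19
Reactants: 30 β-hydroxy ketone
Product: 31 TBDPS ether
Conditions: TBDPSCl, imidazole, CH2Cl2, 0 °C → rt
Reagents that add atoms: tert-butyl(chloro)diphenylsilane, CC(C)(C)[Si](Cl)(c1ccccc1)c1ccccc1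
Why: Silylation of the primary alcohol masks it for the acylation of step 21 with a group that survives the acid of step 20.

Step 20
Reactants: 31 TBDPS ether
Product: 32 cis-5,6-diol
Conditions: AcOH–H2O (4:1), 60 °C
Reagents that add atoms: none
Why: Acetal hydrolysis frees the cis-diol, the TBDPS ether and the β-silyloxy ketone being stable to aqueous acetic acid.

Step 21
Reactants: 32 cis-5,6-diol; 33 3-methylglutaconic anhydride
Product: 35 O-TBDPS tandyukisin C, via stannylene acetal 34 (not isolated)
Conditions: Bu2SnO, toluene, reflux (−H2O); then 33, CH2Cl2, 0 °C → rt; pH 4 buffer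
Reagents that add atoms: none
Why: Stannylene-mediated acylation of a cis-diol occurs at the equatorial oxygen (C5), and the anhydride should open at its non-conjugated carbonyl, so the ester forms on the CH2 side and the ring geometry of the anhydride is kept as the (Z)-enoic acid.

Step 22
Reactants: 35 O-TBDPS tandyukisin C
Product: 36 tandyukisin C
Conditions: HF·pyridine, pyridine, THF, 0 °C → rt
Reagents that add atoms: none
Why: Buffered fluoride desilylation should free the primary alcohol without β-elimination of the β-oxy ketone, acyl migration or isomerisation of the (Z)-enoic acid.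

**Compound list**

1 | (R)-pulegone | C[C@@H]1CCC(=C(C)C)C(=O)C1 | starting material
2 | pulegone oxide (epoxide diastereomers) | C[C@@H]1CCC2(OC2(C)C)C(=O)C1 | intermediate
3 | (5R)-5-methyl-2-(phenylsulfanyl)cyclohexan-1-one (C2 epimers) | C[C@@H]1CCC(Sc2ccccc2)C(=O)C1 | intermediate
4 | (5R)-5-methyl-2-(phenylsulfinyl)cyclohexan-1-one | C[C@@H]1CCC(S(=O)c2ccccc2)C(=O)C1 | intermediate (not isolated)
5 | (R)-5-methylcyclohex-2-en-1-one | C[C@@H]1CC=CC(=O)C1 | intermediate
6 | methyl bromoacetate | COC(=O)CBr | starting material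
7 | cross-conjugated lithium dienolate of 5 | C[C@@H]1CC=CC(O[Li])=C1 | intermediate (not isolated)
8 | methyl 2-[(1S,6R)-6-methyl-2-oxocyclohex-3-en-1-yl]acetate | C[C@@H]1CC=CC(=O)[C@H]1CC(=O)OC | intermediate
9 | methyl 2-[(1S,2S,6R)-2-hydroxy-6-methylcyclohex-3-en-1-yl]acetate | C[C@@H]1CC=C[C@H](O)[C@H]1CC(=O)OC | intermediate
10 | triol ester (C5,C6-cis-diol anti to C4a–OH) | C[C@@H]1C[C@@H](O)[C@@H](O)[C@H](O)[C@H]1CC(=O)OC | intermediate
11 | C5,C6-acetonide alcohol | C[C@@H]1C[C@H]2OC(C)(C)O[C@H]2[C@H](O)[C@H]1CC(=O)OC | intermediate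
12 | acetonide ketone (C4a=O) | C[C@@H]1C[C@H]2OC(C)(C)O[C@H]2C(=O)[C@H]1CC(=O)OC | intermediate
13 | methyl enol ether (E/Z) | C[C@@H]1C[C@H]2OC(C)(C)O[C@H]2C(=COC)[C@H]1CC(=O)OC | intermediate
14 | equatorial C4 aldehyde | C[C@@H]1C[C@H]2OC(C)(C)O[C@H]2[C@H](C=O)[C@H]1CC(=O)OC | intermediate
15 | (R)-2-methylbutanoic acid | CC[C@@H](C)C(=O)O | starting material
16 | (R)-2-methylbutan-1-ol | CC[C@@H](C)CO | intermediate
17 | (R)-2-methylbutanal | CC[C@@H](C)C=O | intermediate
18 | (R,E)-1-iodo-3-methylpent-1-ene | CC[C@@H](C)/C=C/I | intermediate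
19 | [(R,E)-3-methylpent-1-en-1-yl]magnesium bromide | CC[C@@H](C)/C=C/[Mg]Br | intermediate (not isolated)
20 | bromomagnesium alkoxide of the δ-hydroxy ester | C[C@@H]1C[C@H]2OC(C)(C)O[C@H]2[C@H]([C@H](O[Mg]Br)/C=C/[C@H](C)CC)[C@H]1CC(=O)OC | intermediate (not isolated)
21 | trans-fused 4-alkenyl δ-lactone (C1 = CH2) | CC[C@@H](C)/C=C/[C@H]1OC(=O)C[C@H]2[C@H](C)C[C@H]3OC(C)(C)O[C@H]3[C@H]12 | intermediate
22 | lithium enolate of 21 | CC[C@@H](C)/C=C/[C@H]1OC(O[Li])=C[C@H]2[C@H](C)C[C@H]3OC(C)(C)O[C@H]3[C@H]12 | intermediate (not isolated)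
23 | trans-fused 4-alkenyl-1-methyl δ-lactone (C1 epimers; equatorial-methyl epimer shown) | CC[C@@H](C)/C=C/[C@H]1OC(=O)[C@H](C)[C@H]2[C@H](C)C[C@H]3OC(C)(C)O[C@H]3[C@H]12 | intermediate
24 | lithium enolate of 23 | CC[C@@H](C)/C=C/[C@H]1OC(O[Li])=C(C)[C@H]2[C@H](C)C[C@H]3OC(C)(C)O[C@H]3[C@H]12 | intermediate (not isolated)
25 | tert-butyldimethylsilyl ketene acetal of 23 | CC[C@@H](C)/C=C/[C@H]1OC(O[Si](C)(C)C(C)(C)C)=C(C)[C@H]2[C@H](C)C[C@H]3OC(C)(C)O[C@H]3[C@H]12 | intermediate (not isolated)
26 | tert-butyldimethylsilyl ester of 27 | CC[C@@H](C)[C@H]1C=C[C@H]2[C@@H]3OC(C)(C)O[C@@H]3C[C@@H](C)[C@@H]2[C@@]1(C)C(=O)O[Si](C)(C)C(C)(C)C | intermediate (not isolated)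
27 | ring-contracted decalin carboxylic acid (5,6-acetonide) | CC[C@@H](C)[C@H]1C=C[C@H]2[C@@H]3OC(C)(C)O[C@@H]3C[C@@H](C)[C@@H]2[C@@]1(C)C(=O)O | intermediate
28 | C1 methyl ketone | CC[C@@H](C)[C@H]1C=C[C@H]2[C@@H]3OC(C)(C)O[C@@H]3C[C@@H](C)[C@@H]2[C@@]1(C)C(C)=O | intermediate
29 | lithium enolate of 28 | CC[C@@H](C)[C@H]1C=C[C@H]2[C@@H]3OC(C)(C)O[C@@H]3C[C@@H](C)[C@@H]2[C@@]1(C)C(=C)O[Li] | intermediate (not isolated)
30 | β-hydroxy ketone (3-hydroxypropanoyl on C1) | CC[C@@H](C)[C@H]1C=C[C@H]2[C@@H]3OC(C)(C)O[C@@H]3C[C@@H](C)[C@@H]2[C@@]1(C)C(=O)CCO | intermediate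
31 | TBDPS ether of 30 | CC[C@@H](C)[C@H]1C=C[C@H]2[C@@H]3OC(C)(C)O[C@@H]3C[C@@H](C)[C@@H]2[C@@]1(C)C(=O)CCO[Si](c1ccccc1)(c1ccccc1)C(C)(C)C | intermediate
32 | cis-5,6-diol (primary OH as TBDPS ether) | CC[C@@H](C)[C@H]1C=C[C@H]2[C@H](O)[C@H](O)C[C@@H](C)[C@@H]2[C@@]1(C)C(=O)CCO[Si](c1ccccc1)(c1ccccc1)C(C)(C)C | intermediate
33 | 3-methylglutaconic anhydride | CC1=CC(=O)OC(=O)C1 | starting material
34 | 5,6-O-dibutylstannylene acetal of 32 | CC[C@@H](C)[C@H]1C=C[C@H]2[C@@H]3O[Sn](CCCC)(CCCC)O[C@@H]3C[C@@H](C)[C@@H]2[C@@]1(C)C(=O)CCO[Si](c1ccccc1)(c1ccccc1)C(C)(C)C | intermediate (not isolated)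
35 | O-TBDPS tandyukisin C | CC[C@@H](C)[C@H]1C=C[C@H]2[C@H](OC(=O)C/C(C)=C\C(=O)O)[C@H](O)C[C@@H](C)[C@@H]2[C@@]1(C)C(=O)CCO[Si](c1ccccc1)(c1ccccc1)C(C)(C)C | intermediate
36 | tandyukisin C | CC[C@@H](C)[C@H]1C=C[C@H]2[C@H](OC(=O)C/C(C)=C\C(=O)O)[C@H](O)C[C@@H](C)[C@@H]2[C@@]1(C)C(=O)CCO | target

**Step count**

Total: 22 steps. Longest linear sequence: 19 steps (steps 1–10 and 14–22); steps 11–13 make the side-chain fragment.

**Steps most likely to fail**

1. Step 16. The boat [3,3] array may be reached only slowly on the trans-fused lactone, so that the silyl ketene acetal is lost by protodesilylation or by C-silyl and ketene-type decomposition before it rearranges. The fallback sets out from 23 and comes back at 27, using a thermally robust enol ether in place of the ketene acetal. DIBAL-H (CH2Cl2, −78 °C) should reduce 23 to the lactol F1. Mesylation and elimination (MsCl, Et3N, 0 → 40 °C) should give the cyclic allyl vinyl ether, the 2-alkenyl-5-methyl-3,4-dihydro-2H-pyran F2. Heating (o-dichlorobenzene, 190 °C) should bring about the Claisen rearrangement through the same ring-enforced boat, with the same sense at C1 and C2, to the C1 aldehyde F3. Pinnick oxidation (NaClO2, NaH2PO4, 2-methyl-2-butene) then gives 27.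

2. Step 14. Facial selectivity in the addition to the aldehyde may be poor, through competition of the second Felkin rotamer or chelation, so that the C4 epimer forms and lactonises as well. The fallback sets out from 14 (with 18) and comes back at 21. The addition is run as before and the C4-epimeric lactone F4 is separated. It is opened with LiOH (THF–H2O) to the C4-epimeric hydroxy acid F5, which is closed again by Mitsunobu lactonisation (PPh3, DIAD, toluene, 0 °C). This inverts C4 and should give 21.

3. Step 21. Acyl transfer may go to the C6 oxygen or to both oxygens, or proton transfer from the CH-acidic anhydride to the tin alkoxide may stall the acylation. The fallback sets out from 32 and comes back at 35, differentiating the diol before the acylation. 2-Chloro-1,1,1-trimethoxyethane (CSA cat., CH2Cl2) should give the cyclic orthoester F6. Opening in aqueous acetic acid at rt should give the axial ester, the C6 chloroacetate F7, with the equatorial C5–OH free. Acylation of F7 with 33 (pyridine, CH2Cl2) should give the C5 glutaconate C6 chloroacetate F8. Thiourea (NaHCO3, MeOH–THF, 50 °C) removes the chloroacetate and gives 35.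

**Further compounds**

F1 | step 16 | lactol from 23 (anomers) | CC[C@@H](C)/C=C/[C@H]1OC(O)[C@H](C)[C@H]2[C@H](C)C[C@H]3OC(C)(C)O[C@H]3[C@H]12
F2 | step 16 | 2-alkenyl-5-methyl-3,4-dihydro-2H-pyran (cyclic allyl vinyl ether) | CC[C@@H](C)/C=C/[C@H]1OC=C(C)[C@H]2[C@H](C)C[C@H]3OC(C)(C)O[C@H]3[C@H]12
F3 | step 16 | ring-contracted C1 aldehyde | CC[C@@H](C)[C@H]1C=C[C@H]2[C@@H]3OC(C)(C)O[C@@H]3C[C@@H](C)[C@@H]2[C@@]1(C)C=O
F4 | step 14 | C4-epimeric lactone (alkenyl axial) | CC[C@@H](C)/C=C/[C@@H]1OC(=O)C[C@H]2[C@H](C)C[C@H]3OC(C)(C)O[C@H]3[C@H]12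
F5 | step 14 | C4-epimeric hydroxy acid | C[C@@H]1C[C@H]2OC(C)(C)O[C@H]2[C@H]([C@@H](O)/C=C/[C@H](C)CC)[C@H]1CC(=O)O
F6 | step 21 | 5,6-cyclic ortho(chloroacetate) of 32 | CC[C@@H](C)[C@H]1C=C[C@H]2[C@@H]3OC(CCl)(OC)O[C@@H]3C[C@@H](C)[C@@H]2[C@@]1(C)C(=O)CCO[Si](c1ccccc1)(c1ccccc1)C(C)(C)C
F7 | step 21 | C6 chloroacetate with free C5–OH | CC[C@@H](C)[C@H]1C=C[C@H]2[C@H](O)[C@H](OC(=O)CCl)C[C@@H](C)[C@@H]2[C@@]1(C)C(=O)CCO[Si](c1ccccc1)(c1ccccc1)C(C)(C)C
F8 | step 21 | C5 (Z)-3-methylglutaconate C6 chloroacetate | CC[C@@H](C)[C@H]1C=C[C@H]2[C@H](OC(=O)C/C(C)=C\C(=O)O)[C@H](OC(=O)CCl)C[C@@H](C)[C@@H]2[C@@]1(C)C(=O)CCO[Si](c1ccccc1)(c1ccccc1)C(C)(C)C
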